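Ring C is cut at C2–C3 and O1–C8a, so that C2 and O1 come from the carbonyl group of 4-methoxybenzaldehyde and C3–C4–C4a–C8a from an ortho-fluoroacetophenone. The key step is a one-pot formal hetero-[4+2] annulation: a catalytic asymmetric Mukaiyama aldol sets C2 (S), then fluoride unmasks the aldolate oxygen, which displaces fluoride at C8a by SNAr. It exploits the C4 ketone of ring C, which makes C3 an enol silane carbon and activates the ortho carbon C8a of ring A. The precursor is the trimethylsilyl enol ether of a 2-fluoro-6-prenyloxy acetophenone; the 5-O-prenyl group is then moved to C8 by a para-Claisen–Cope rearrangement.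

Key step: step 3

Assumption 1: ketone 1 is taken as a purchasable fluoroaromatic building block (it is otherwise one step from 3,5-difluoroanisole by lithiation between the two fluorines and acylation).
Assumption 2: the sense of induction of the oxazaborolidinone is taken by analogy with simple aryl aldehydes and aryl methyl ketone enol silanes (D-tryptophan-derived catalyst, Si-face attack); if the first run shows the opposite sense, the L-tryptophan-derived catalyst is used instead.

Step 1
Reactants: 1 1-(2,6-difluoro-4-methoxyphenyl)ethanone; 2 3-methylbut-2-en-1-ol (prenyl alcohol)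
Product: 3 1-[2-fluoro-4-methoxy-6-(3-methylbut-2-enyloxy)phenyl]ethanone
Conditions: 2 (1.05 equiv), NaH (1.05 equiv), THF, 0 °C; then 1, 0 °C to rt
Reagents that add atoms: none
Why: Nucleophilic aromatic substitution in which sodium prenyloxide displaces one of the two symmetry-equivalent fluorides ortho to the acetyl group, so the regiochemistry is fixed by symmetry and the new ortho alkoxy donor slows a second substitution at one equivalent of alkoxide.

Step 2
Reactants: 3 1-[2-fluoro-4-methoxy-6-(3-methylbut-2-enyloxy)phenyl]ethanone
Product: 4 trimethyl({1-[2-fluoro-4-methoxy-6-(3-methylbut-2-enyloxy)phenyl]ethenyl}oxy)silane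
Conditions: TMSOTf (1.2 equiv), Et3N (1.5 equiv), CH2Cl2, 0 °C; non-aqueous work-up, used crude
Reagents that add atoms: trimethylsilyl trifluoromethanesulfonate, C[Si](C)(C)OS(=O)(=O)C(F)(F)F
Why: Soft enolisation of the methyl ketone with a silyl triflate and an amine gives the only possible enol silane, and the aryl fluoride and the allyl aryl ether are inert to these conditions.

Step 3
Reactants: 4 trimethyl({1-[2-fluoro-4-methoxy-6-(3-methylbut-2-enyloxy)phenyl]ethenyl}oxy)silane (1.15 equiv); 5 4-methoxybenzaldehyde (1.0 equiv)
Product: 7 (2S)-7-methoxy-2-(4-methoxyphenyl)-5-(3-methylbut-2-enyloxy)-2,3-dihydro-4H-chromen-4-one, via (S)-aldol trimethylsilyl ether 6 (not isolated)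
Conditions: (R)-2-butyl-4-(1H-indol-3-ylmethyl)-3-(4-methylphenylsulfonyl)-1,3,2-oxazaborolidin-5-one (20 mol%), EtCN, −78 °C; then CsF (1.5 equiv), 18-crown-6, DMF, −20 °C to rt
Reagents that add atoms: none
Why: The boron Lewis acid binds the formyl oxygen of 5 and shields its Re face, so C3 of enol silane 4 adds to the Si face and silyl transfer gives the (S)-configured aldol silyl ether 6 (C2–C3 bond); fluoride then removes the silyl group and the freed alkoxide O1 adds to C8a, ortho to the C4 carbonyl, to give an anionic σ-adduct that expels fluoride (O1–C8a bond). The closest known reaction types are the catalytic asymmetric Mukaiyama aldol addition of aryl methyl ketone enol silanes to aromatic aldehydes and the fluoride-triggered desilylative SNAr of silyl ethers on acyl-activated aryl fluorides, telescoped here into a formal hetero-[4+2] annulation. Ring C closes as a six-membered ring by intramolecular SNAr, formally a 6-endo-trig addition of O1 to C8a of the C8a=C4a–C4=O unit followed by elimination. The C2 stereocentre is set by the catalyst in the aldol stage and is not touched by the ring closure, because no bond at C2 is made or broken there. The step needs the ring closure to outrun retro-aldol cleavage and E1cB dehydration of the aldolate, which the substrate supports because fluoride is the best SNAr nucleofuge, C8a is ortho to the acyl group and meta to both alkoxy donors, and C8a is the only ring A carbon that carries a nucleofuge, so the regiochemistry of closure is fixed.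

Step 4
Reactants: 7 (2S)-7-methoxy-2-(4-methoxyphenyl)-5-(3-methylbut-2-enyloxy)-2,3-dihydro-4H-chromen-4-one
Product: 10 Flowerine, via C6 ortho-dienone 8 (not isolated), via C8 para-dienone 9 (not isolated)
Conditions: Eu(fod)3 (tris(6,6,7,7,8,8,8-heptafluoro-2,2-dimethyloctane-3,5-dionato)europium, 10 mol%), CHCl3, 60 °C
Reagents that add atoms: none
Why: Lewis-acid-catalysed aromatic Claisen rearrangement of the 5-O-prenyl ether to C6 (the only free ortho carbon), Cope rearrangement from C6 to C8 and enolisation (para-Claisen–Cope) should place the prenyl group at C8 and free the 5-OH, with europium chelated between the C4 carbonyl and O5 and with no bond at C2 involved.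

Compound list
1 | 1-(2,6-difluoro-4-methoxyphenyl)ethanone | CC(=O)c1c(F)cc(OC)cc1F | starting material
2 | 3-methylbut-2-en-1-ol (prenyl alcohol) | CC(C)=CCO | starting material
3 | 1-[2-fluoro-4-methoxy-6-(3-methylbut-2-enyloxy)phenyl]ethanone | CC(=O)c1c(F)cc(OC)cc1OCC=C(C)C | intermediate
4 | trimethyl({1-[2-fluoro-4-methoxy-6-(3-methylbut-2-enyloxy)phenyl]ethenyl}oxy)silane | C=C(O[Si](C)(C)C)c1c(F)cc(OC)cc1OCC=C(C)C | intermediate
5 | 4-methoxybenzaldehyde | COc1ccc(C=O)cc1 | starting material
6 | (3S)-1-[2-fluoro-4-methoxy-6-(3-methylbut-2-enyloxy)phenyl]-3-(4-methoxyphenyl)-3-(trimethylsilyloxy)propan-1-one | COc1ccc([C@H](CC(=O)c2c(F)cc(OC)cc2OCC=C(C)C)O[Si](C)(C)C)cc1 | intermediate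
7 | (2S)-7-methoxy-2-(4-methoxyphenyl)-5-(3-methylbut-2-enyloxy)-2,3-dihydro-4H-chromen-4-one | COc1ccc([C@@H]2CC(=O)c3c(OCC=C(C)C)cc(OC)cc3O2)cc1 | intermediate
8 | (2S)-7-methoxy-2-(4-methoxyphenyl)-6-(2-methylbut-3-en-2-yl)-2,3-dihydro-4H-chromene-4,5(6H)-dione (C6 not defined) | COc1ccc([C@@H]2CC(=O)C3=C(O2)C=C(OC)C(C(C)(C)C=C)C3=O)cc1 | intermediate
9 | (2S)-7-methoxy-2-(4-methoxyphenyl)-8-(3-methylbut-2-enyl)-2,3-dihydro-4H-chromene-4,5(8H)-dione (C8 not defined) | COc1ccc([C@@H]2CC(=O)C3=C(O2)C(CC=C(C)C)C(OC)=CC3=O)cc1 | intermediate
10 | Flowerine, (2S)-5-hydroxy-7-methoxy-2-(4-methoxyphenyl)-8-(3-methylbut-2-enyl)-2,3-dihydro-4H-chromen-4-one | COc1ccc([C@@H]2CC(=O)c3c(O)cc(OC)c(CC=C(C)C)c3O2)cc1 | target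

Total step count: 4. Longest linear sequence: 4 steps (1 → 3 → 4 → 7 → 10).

Steps most likely to fail

1. Step 3. After desilylation, retro-aldol cleavage or E1cB dehydration of the aldolate may compete with ring closure, which loses material and erodes enantiomeric purity through uncatalysed re-addition. The product ring may also open and reclose in the basic fluoride medium, and the electron-rich aldehyde may add sluggishly in the aldol stage. Enantiomeric purity of 7 would be checked by chiral HPLC and raised by recrystallisation if needed. The fallback sets out from 3 and comes back at 7, and sets C2 by aryl transfer instead. Ketone 3 is formylated with ethyl formate and NaH in THF; the enolate oxygen of the resulting hydroxymethylene ketone should close onto the fluorinated carbon by SNAr in the same flask to give 7-methoxy-5-(3-methylbut-2-enyloxy)-4H-chromen-4-one F1. Asymmetric conjugate addition of 4-methoxyphenylboronic acid to F1 should then give 7 under non-basic conditions (Pd(OCOCF3)2, the enantiomer of 4-tert-butyl-2-(pyridin-2-yl)-4,5-dihydrooxazole that leads to the (2S) product, NH4PF6, H2O, ClCH2CH2Cl, 60 °C).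

2. Step 4. The rearrangement may stop at the ortho stage if dienone 8 enolises before the Cope shift, giving poor positional selectivity between C6 and C8. Lewis acid and heat may also open ring C reversibly and erode the C2 configuration. The fallback sets out from 3 and comes back at 10, and moves the rearrangement ahead of the stereocentre. Thermal para-Claisen–Cope rearrangement of 3 (N,N-diethylaniline, 190 °C), in which the acetyl group blocks one ortho position, should give 1-[2-fluoro-6-hydroxy-4-methoxy-3-(3-methylbut-2-enyl)phenyl]ethanone F2. Chloromethyl methyl ether and iPr2NEt in CH2Cl2 then protect the phenol as 1-[2-fluoro-4-methoxy-6-(methoxymethoxy)-3-(3-methylbut-2-enyl)phenyl]ethanone F3. TMSOTf and Et3N convert this into trimethyl({1-[2-fluoro-4-methoxy-6-(methoxymethoxy)-3-(3-methylbut-2-enyl)phenyl]ethenyl}oxy)silane F4. The protocol of step 3 with 5 should pass through (3S)-1-[2-fluoro-4-methoxy-6-(methoxymethoxy)-3-(3-methylbut-2-enyl)phenyl]-3-(4-methoxyphenyl)-3-(trimethylsilyloxy)propan-1-one F5, which is not isolated. Ring closure of that intermediate should give (2S)-7-methoxy-5-(methoxymethoxy)-2-(4-methoxyphenyl)-8-(3-methylbut-2-enyl)-2,3-dihydro-4H-chromen-4-one F6. Catalytic HCl in MeOH at rt then removes the acetal and gives 10.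

3. Step 1. Mono-selectivity may be lost (second fluoride displaced), or the alkoxide may be consumed by enolisation and self-condensation of the methyl ketone. The fallback sets out from 1 and comes back at 3, and installs the oxygen before the prenyl group. KOH in DMSO–H2O (60 °C) replaces one fluoride by hydroxide; the phenoxide formed switches the ring off toward a second substitution and should give, after acidification with aqueous HCl, 1-(2-fluoro-6-hydroxy-4-methoxyphenyl)ethanone F7. Williamson alkylation of F7 with 1-bromo-3-methylbut-2-ene (K2CO3, acetone, reflux) gives 3.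

Further compounds
F1 | step 3 | 7-methoxy-5-(3-methylbut-2-enyloxy)-4H-chromen-4-one | COc1cc(OCC=C(C)C)c2c(c1)OC=CC2=O
F2 | step 4 | 1-[2-fluoro-6-hydroxy-4-methoxy-3-(3-methylbut-2-enyl)phenyl]ethanone | CC(=O)c1c(O)cc(OC)c(CC=C(C)C)c1F
F3 | step 4 | 1-[2-fluoro-4-methoxy-6-(methoxymethoxy)-3-(3-methylbut-2-enyl)phenyl]ethanone | CC(=O)c1c(OCOC)cc(OC)c(CC=C(C)C)c1F
F4 | step 4 | trimethyl({1-[2-fluoro-4-methoxy-6-(methoxymethoxy)-3-(3-methylbut-2-enyl)phenyl]ethenyl}oxy)silane | C=C(O[Si](C)(C)C)c1c(OCOC)cc(OC)c(CC=C(C)C)c1F
F5 | step 4 | (3S)-1-[2-fluoro-4-methoxy-6-(methoxymethoxy)-3-(3-methylbut-2-enyl)phenyl]-3-(4-methoxyphenyl)-3-(trimethylsilyloxy)propan-1-one | COc1ccc([C@H](CC(=O)c2c(F)c(CC=C(C)C)c(OC)cc2OCOC)O[Si](C)(C)C)cc1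
F6 | step 4 | (2S)-7-methoxy-5-(methoxymethoxy)-2-(4-methoxyphenyl)-8-(3-methylbut-2-enyl)-2,3-dihydro-4H-chromen-4-one | COc1ccc([C@@H]2CC(=O)c3c(OCOC)cc(OC)c(CC=C(C)C)c3O2)cc1
F7 | step 1 | 1-(2-fluoro-6-hydroxy-4-methoxyphenyl)ethanone | CC(=O)c1c(O)cc(OC)cc1F
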